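At late times the theta flask, which is the flask asked about, shows D lying level, 29% at 2.50 d and 31% at 5.00 d, while L falls from 49% to 25%; L loses more than D gains, so what leaves L does not stay as D.

common to all: E 390 mM

| charge | L | temperature | remark | time |
|---|---|---|---|---|
| theta | 3 M | 25 °C | the very flask that is asked about, followed so far |  |
| epsilon | 2 M | 31 °C | run made earlier |  |
| flask | 3.0 M | 25 °C |  | 8.0 d |

- theta (time / d: D / %, L / %): 0.417: 8, 89; 0.833: 17, 79; 1.25: 22, 68; 2.50: 29, 49; 5.00: 31, 25
- epsilon (time / h: D / %, L / %): 4.00: 5, 89; 10.0: 17, 83; 20.0: 23, 68; 30.0: 25, 51; 40.0: 32, 47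

(standard deviation of a reading: 2 percentage points)

- Saturday's: at 8.0 d take out 90% of the D then present, then wait 2.5 d
- Thursday's: change nothing and wait 2.5 d more
- Monday's: at 8.0 d add E, 100% of the amount charged, then wait 2.5 d
- Wednesday's: at 8.0 d raise the temperature by 10 K, then wait 2.5 d

- D taken out counts as made
- the earlier runs were read with a standard deviation of 2 percentage points
- additions bring no volume worth counting

* D, in percent of the L first charged, at 8.0 d
* what to do for the largest gain in D; "none" if nothing gains more than 2 percentage points (Saturday's / Thursday's / Monday's / Wednesday's / none)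
* D present, with what was taken out counted in, in percent of the L first charged, after Saturday's
* D present, with what was taken out counted in, in percent of the L first charged, after Monday's

L is the curve that can be reckoned, and logarithms straighten it. Counted in decades (factors of 10) below the charge, the last theta reading stands 0.602 down, so the decade time of L, the time in which c_L falls by one decade, reads 8.30 d. That line gives 50.0% at 2.50 d, where 49% was read, so it holds while c_L falls to a quarter of its charge: a pseudo-first-order fall, in which the percentages of the theta flask do not depend on the charge of L.

The curve can now be drawn. L starts down at 0.277 d⁻¹ of the charge, steeper than the rise of D, 0.204 d⁻¹ over the first 0.833 d. D bends between 1.25 d and 2.50 d and runs into a level near 30.0%, which L crosses at 4.34 d. At 8.0 d L stands at 10.9%, and this reckoning keeps D at its level. A further 2.5 d takes 5.4 percentage points more from L, so Saturday's is reckoned near 35.4%. The last epsilon reading, 47% of L at 40.0 h, gives a decade time of 5.08 d at 31 °C, shorter than the theta one, with the charge of L differing as well. This figure is for L, and this reckoning carries none for D under heat. Both runs were charged with the same E, so the readings give no figure for added E.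

The forecast differs, with D at 21% (from 18% to 24%), “already past its peak”, 23.5% after Saturday's, 9% after Monday's, and Saturday's as the choice.

The flask gives D 29.2% and L 11.1% at 8.00 d; Wednesday's gains 19 points, Saturday's reaches 42.7%, and Monday's ends at 26.8%.

    D + E ⇌ J + E, rate k1*[E]*[D] forward; the back reaction follows from the equilibrium constant (K = 1.30, k = 0.0750 L mol⁻¹ h⁻¹, Ea = 70.0 kJ mol⁻¹, ΔH = −51.0 kJ mol⁻¹)
    J ⇌ X (K = 1.60, k = 0.0110 h⁻¹, Ea = 109 kJ mol⁻¹, ΔH = −83.0 kJ mol⁻¹)
    L + E ⇌ D + E, rate k3*[L]*[E] forward; the back reaction follows from the equilibrium constant (K = 20.0, k = 0.0310 L mol⁻¹ h⁻¹, Ea = 69.0 kJ mol⁻¹, ΔH = 31.0 kJ mol⁻¹)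
    (constants at 25 °C)

Saturday's gains 14 points, more than the 5.4 points that the decade time allots to L; the other 8.1 points has come by a route other than L, and the equations hold a way back from J, which stood at 31.0%. The neighbouring flask has 1.8 M of L. The decade time carries no charge of L in it, so the same reckoning gives 10.9% left at 8.00 d, and that neighbouring flask holds 11.1% of L then, with D at 29.2%.

Readings and results are calculated on assumed constants; the scatter is artificial.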